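The target (10) is cut at the bond between C2 of ring C (the chromanone O-ring) and C5 of the benzofuran, and in the same move a C2–C4 bond is drawn across ring C. This gives aryl bromide 8 and racemic cyclopropanol 4, in which the O-ring is still five-membered (O1, C2, C4, C4a, C8a) and C3H2 is only a cyclopropane bridge.
Enabling feature: ring C is a β-aryloxy ketone. C4=O and C2 stand 1,3 across C3H2 and C2 bears the ring oxygen O1, so C2 is the homoenolate (β) carbon of the ketone and its radical is stabilised by the O1 lone pair. Cyclopropanol scission delivers exactly this radical.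
4 comes from commercial 6-methoxybenzofuran-3(2H)-one 1 (ring A plus the five-membered O-ring) by O-silylation, CH2 transfer and desilylation. 8 comes from 4-bromo-2-iodophenol 5 and 4-ethynylanisole 6 by Sonogashira coupling and furan closure.
Ring order: ring A and the five-membered O-ring are bought, the cyclopropane is fused on (step 2), and the furan ring of the benzofuran is closed (step 4). Ring C reaches six members last (step 5), together with the fragment union and the only stereocentre.

Key step: step 5

Assumption: the sense of induction of the chiral nickel catalyst towards the new radical cannot be predicted with certainty. The ligand antipode that favours the (2S)-product is the one used.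

Step 1
Reactants: 1 6-methoxybenzofuran-3(2H)-one
Product: 2 tert-butyl[(6-methoxybenzofuran-3-yl)oxy]dimethylsilane (the aromatic silyl enol ether of 1)
Conditions: TBSOTf, Et3N, CH2Cl2, 0 °C
Reagents that add atoms: tert-butyldimethylsilyl triflate (TBSOTf), CC(C)(C)[Si](C)(C)OS(=O)(=O)C(F)(F)F
Why: Soft enolisation with Et3N and capture by the hard silyl triflate (silyl enol ether formation) should go to oxygen only, because O-silylation aromatises the five-membered ring to a benzofuran.

Step 2
Reactants: 2 tert-butyl[(6-methoxybenzofuran-3-yl)oxy]dimethylsilane
Product: 3 (±)-6b-(tert-butyldimethylsilyloxy)-4-methoxy-1a,6b-dihydro-1H-cyclopropa[b]benzofuran (a CH2 bridges the former C2 and C3 of the benzofuran, cis-fused)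
Conditions: Et2Zn, CH2I2, CH2Cl2, 0 °C to rt; pyridine quench
Reagents that add atoms: diiodomethane, ICI
Why: The Furukawa variant of the Simmons–Smith cyclopropanation of a silyl enol ether transfers CH2 suprafacially from the electrophilic zinc carbenoid to the C2=C3 bond, which carries two oxygen donors and only weak furan aromaticity, so the only possible cis-fused racemate should form (both stereocentres are erased again in step 5).

Step 3
Reactants: 3 (±)-6b-(tert-butyldimethylsilyloxy)-4-methoxy-1a,6b-dihydro-1H-cyclopropa[b]benzofuran
Product: 4 (±)-4-methoxy-1a,6b-dihydro-1H-cyclopropa[b]benzofuran-6b-ol (bridgehead cyclopropanol, used soon after isolation)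
Conditions: TBAF, AcOH, THF, 0 °C
Reagents that add atoms: none
Why: Fluoride-induced silyl ether cleavage works on the bridgehead Si–O bond, and the acetic acid buffer protonates the cyclopropanolate at once, so that base-induced homoenolate opening is held back and the two ring-fusion stereocentres are untouched.

Step 4
Reactants: 5 4-bromo-2-iodophenol; 6 4-ethynylanisole (1-ethynyl-4-methoxybenzene)
Product: 8 5-bromo-2-(4-methoxyphenyl)benzofuran, via 4-bromo-2-[(4-methoxyphenyl)ethynyl]phenol 7 (not isolated)
Conditions: PdCl2(PPh3)2 (cat.), CuI (cat.), Et3N, DMF, rt then 60 °C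
Reagents that add atoms: none
Why: A domino Sonogashira coupling at the more reactive C–I bond followed by metal-assisted 5-endo-dig hydroalkoxylation of the o-alkynylphenol should build the 2-arylbenzofuran and leave the C–Br bond for step 5.

Step 5
Reactants: 4 (±)-4-methoxy-1a,6b-dihydro-1H-cyclopropa[b]benzofuran-6b-ol; 8 5-bromo-2-(4-methoxyphenyl)benzofuran
Product: 10 target (2S enantiomer), via 7-methoxy-4-oxochroman-2-yl radical 9 (not isolated)
Conditions: 4CzIPN (cat.), NiBr2(dme) (cat.), twofold-symmetric 4,4'-diisopropyl-1,1'-diaryl-2,2'-bi(imidazoline) ligand (cat., antipode chosen for the (2S)-product), K2HPO4, DMA, blue LED, 25 °C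
Reagents that add atoms: none
Why: Proposed new method: Photoexcited 4CzIPN removes one electron from the electron-rich ring A of 4, phosphate takes the O–H proton, and the cyclopropyloxy radical so formed breaks the C2–C4 bond that the cyclopropane shares with the five-membered O1–C2–C4–C4a–C8a ring, so that C3H2 becomes a ring member, C4 becomes the ketone and the six-membered radical 9 results; 9 is caught by the chiral aryl nickel bromide formed from 8 and zerovalent nickel, reductive elimination from trivalent nickel makes the C2–aryl bond, and the reduced photocatalyst returns monovalent to zerovalent nickel, so the step is redox-neutral. The closest known reaction types are the photoredox/nickel β-arylation of cyclopropanols with aryl bromides, the oxidative one-carbon ring expansion of bicyclic cyclopropanols and siloxycyclopropanes (the same cyclopropyloxy radical as in the Dowd–Beckwith ring expansion) and the enantioselective photochemical nickel arylation of cyclic α-oxy radicals; new is their union on a 2-oxabicyclo[3.1.0]hexanol. No ring is closed by cyclisation: ring C arises by scission of the zero-atom bridge of the bicycle, five ring atoms plus the cyclopropane CH2 giving six. The only stereocentre, C2, is set in the bond-forming event at nickel under control of the twofold-symmetric chiral ligand, and since both stereocentres of racemic 4 are erased in planar 9 the step is stereoconvergent. The step needs inner-bond rather than outer-bond scission, which O1 on C2 secures by stabilising the secondary radical, while a primary radical from outer scission would re-close onto the aryl ketone and drain into 9. It also needs coupling at one aryl carbon only, secured by the single C–Br bond of 8, and a base too weak for retro-oxa-Michael racemisation of the flavanone, hence K2HPO4.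

Compound list
1 | 6-methoxybenzofuran-3(2H)-one | COc1ccc2C(=O)COc2c1 | starting material
2 | tert-butyl[(6-methoxybenzofuran-3-yl)oxy]dimethylsilane | COc1ccc2c(O[Si](C)(C)C(C)(C)C)coc2c1 | intermediate
3 | (±)-6b-(tert-butyldimethylsilyloxy)-4-methoxy-1a,6b-dihydro-1H-cyclopropa[b]benzofuran (racemic, cis fusion is the only one possible) | COc1ccc2c(c1)OC1CC21O[Si](C)(C)C(C)(C)C | intermediate
4 | (±)-4-methoxy-1a,6b-dihydro-1H-cyclopropa[b]benzofuran-6b-ol (racemic, cis fusion) | COc1ccc2c(c1)OC1CC21O | intermediate
5 | 4-bromo-2-iodophenol | Oc1ccc(Br)cc1I | starting material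
6 | 4-ethynylanisole | C#Cc1ccc(OC)cc1 | starting material
7 | 4-bromo-2-[(4-methoxyphenyl)ethynyl]phenol (not isolated) | Oc1ccc(Br)cc1C#Cc1ccc(OC)cc1 | intermediate
8 | 5-bromo-2-(4-methoxyphenyl)benzofuran | COc1ccc(-c2cc3cc(Br)ccc3o2)cc1 | intermediate
9 | 7-methoxy-4-oxochroman-2-yl radical (not isolated) | COc1ccc2C(=O)C[CH]Oc2c1 | intermediate
10 | (2S)-7-methoxy-2-[2-(4-methoxyphenyl)benzofuran-5-yl]chroman-4-one | COc1ccc(-c2cc3cc([C@@H]4CC(=O)c5ccc(OC)cc5O4)ccc3o2)cc1 | target

Total step count: 5. Longest linear sequence: 4 (steps 1, 2, 3, 5).

Steps most likely to fail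

1. Step 5.
- What may go wrong: scission of the outer cyclopropane bond through a two-electron nickel homoenolate pathway; hydrogen-atom capture or β-hydride loss at C2 before the C–C bond forms; weak facial discrimination at nickel.
- The fallback uses known chemistry and still lets the O-ring grow from five to six members. It sets out from 3 and 8 and comes back at 10.
- FeCl3 in DMF at 0 °C oxidises 3 with inner-bond scission and chlorine transfer (the FeCl3-induced one-carbon ring expansion of siloxycyclopropanes) to (±)-2-chloro-7-methoxychroman-4-one F1.
- NaOAc in MeOH then eliminates HCl to give 7-methoxy-4H-chromen-4-one F2.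
- In parallel, n-BuLi (THF, −78 °C) turns 8 into [2-(4-methoxyphenyl)benzofuran-5-yl]lithium F3. B(OiPr)3 followed by dilute HCl converts it into [2-(4-methoxyphenyl)benzofuran-5-yl]boronic acid F4.
- A base-free palladium-catalysed asymmetric conjugate addition of F4 to F2 should give 10. Conditions: Pd(OCOCF3)2, the t-BuPyOx antipode that leads to the (2S)-product, NH4PF6, H2O, 1,2-dichloroethane, 60 °C.

2. Step 2.
- What may go wrong: sluggish carbenoid transfer to the partly aromatic C2=C3 bond, and opening of the siloxycyclopropane by the zinc iodide that builds up.
- The fallback changes the carbene and with it the way the ring grows. It sets out from 2 and comes back at 10.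
- Dibromocarbene (CHBr3, KOt-Bu, pentane, −20 °C) adds to 2 to give (±)-1,1-dibromo-6b-(tert-butyldimethylsilyloxy)-4-methoxy-1a,6b-dihydro-1H-cyclopropa[b]benzofuran F5.
- F5 should open on warming by cyclopropyl-to-allyl cation ring opening with loss of the silyl bromide, giving the ring-expanded 3-bromo-7-methoxy-4H-chromen-4-one F6.
- Formate hydrodebromination (HCO2Na, Pd(PPh3)4, DMF, 80 °C) gives 7-methoxy-4H-chromen-4-one F2.
- F2 is joined with [2-(4-methoxyphenyl)benzofuran-5-yl]boronic acid F4 by the asymmetric conjugate addition described above to reach 10.

3. Step 3.
- What may go wrong: premature opening of the free cyclopropanol to a ketone through its alkoxide during fluoride treatment or on silica.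
- The fallback avoids the silyl group altogether. It sets out from 1 and comes back at 4.
- LiHMDS (THF, −78 °C) gives lithium 6-methoxybenzofuran-3-olate F7.
- The samarium carbenoid made from SmI2 and CH2I2 (−78 °C to rt) cyclopropanates F7 under direction by the oxido group. A cold NH4Cl work-up frees 4, which is carried into step 5 without chromatography.

Further compounds
F1 | step 5 | (±)-2-chloro-7-methoxychroman-4-one | COc1ccc2C(=O)CC(Cl)Oc2c1
F2 | step 5 | 7-methoxy-4H-chromen-4-one | COc1ccc2c(=O)ccoc2c1
F3 | step 5 | [2-(4-methoxyphenyl)benzofuran-5-yl]lithium | [Li]c1ccc2oc(-c3ccc(OC)cc3)cc2c1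
F4 | step 5 | [2-(4-methoxyphenyl)benzofuran-5-yl]boronic acid | COc1ccc(-c2cc3cc(B(O)O)ccc3o2)cc1
F5 | step 2 | (±)-1,1-dibromo-6b-(tert-butyldimethylsilyloxy)-4-methoxy-1a,6b-dihydro-1H-cyclopropa[b]benzofuran | COc1ccc2c(c1)OC1C(Br)(Br)C21O[Si](C)(C)C(C)(C)C
F6 | step 2 | 3-bromo-7-methoxy-4H-chromen-4-one | COc1ccc2c(=O)c(Br)coc2c1
F7 | step 3 | lithium 6-methoxybenzofuran-3-olate | COc1ccc2c([O-])coc2c1.[Li+]
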